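**Retrosynthetic overview**
- Presumed biosynthesis: a C20 acyl starter plus malonate units gives a 3,7-dioxoacyl thioester, which closes C2→C7 by aldol condensation and then loses the C1 carboxyl (alkylresorcinol-type pathway stopped before aromatisation).
- Target ⇐ dimethyl 4-nonadecyl-2-oxocyclohex-3-ene-1,3-dicarboxylate by hydrolysis and loss of two CO2 (both carboxyls are "malonate" carbons).
- That ring ⇐ one-flask [3+3] annulation: Michael addition of dimethyl 3-oxopentanedioate to nonadecyl vinyl ketone, then closure of the ester-activated CH2 onto the fatty-acyl ketone (the C2→C7 bond). The linear 3,7-dioxo ester is never made stepwise.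
- Vinyl ketone (handled as its stable β-chloro ketone) ⇐ icosanoic acid + ethylene.
- Ring order: one carbocycle only, formed in step 2.

Assumption: the target, 3-nonadecylcyclohex-2-en-1-one (C25H46O), has no stereocentre, so it is achiral and needs no stereocontrol. The sp3 centres in 7–10 are racemic or epimerisable and are destroyed in step 3, so their SMILES carry no stereodescriptors.

**Route**

Step 1
Reactants: 1 icosanoic acid (arachidic acid); 2 ethylene
Product: 4 1-chlorodocosan-3-one, via icosanoyl chloride 3 (not isolated)
Conditions: (COCl)2 (1.3 equiv), DMF (cat.), CH2Cl2, 0 °C→rt, evaporate; AlCl3 (1.2 equiv), C2H4 (1 atm, bubbled), CH2Cl2, 0–5 °C, 3 h; ice/1 M HCl; recrystallise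
Reagents that add atoms: oxalyl chloride, ClC(=O)C(=O)Cl; aluminium chloride, Cl[Al](Cl)Cl (chloride pool for the new C–Cl bond via AlCl4−)
Why: The acid chloride acylates ethylene in a Friedel–Crafts-type alkene acylation (Darzens–Nenitzescu); the acylium ion adds to the C=C and chloride from AlCl4− caps the cation, giving a storable β-chloro ketone in place of the polymerisation-prone vinyl ketone, with no stereocentre formed.

Step 2
Reactants: 4 1-chlorodocosan-3-one; 5 dimethyl 3-oxopentanedioate (dimethyl acetone-1,3-dicarboxylate)
Product: 9 dimethyl 4-nonadecyl-2-oxocyclohex-3-ene-1,3-dicarboxylate, via docos-1-en-3-one 6 (not isolated), via Michael adduct 7 (not isolated), via aldol 8 (not isolated)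
Conditions: 5 (3 equiv), K2CO3 (1.5 equiv), THF–MeOH 9:1, 4 added over 2 h, 0 °C→rt, 6 h; then AcOH (3 equiv), piperidine (0.2 equiv), toluene, reflux, Dean–Stark, 6 h; crystallise from MeOH
Reagents that add atoms: none
Why: This is a one-flask [3+3] annulation from known reaction types: E1cB loss of HCl unmasks the vinyl ketone, the enolate of 5 adds to it (Michael), and piperidinium acetate closes the ring by intramolecular Knoevenagel (aldol) condensation of the remaining ketone/ester-flanked CH2 (pKa about 11, the counterpart of C2 of the 3,7-dioxoacyl chain) onto the chain ketone (counterpart of C7), with alkoxide-free conditions excluding the competing Claisen closure; the one sp3 centre formed is racemic and is erased in step 3.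

Step 3
Reactants: 9 dimethyl 4-nonadecyl-2-oxocyclohex-3-ene-1,3-dicarboxylate
Product: 13 3-nonadecylcyclohex-2-en-1-one, via half-acid 10 (not isolated), via keto ester 11 (not isolated), via keto acid 12 (not isolated)
Conditions: AcOH–H2O–conc. H2SO4 (6:3:1), reflux, 8–12 h, N2; hexane extraction, silica plug, recrystallise (acetone, −20 °C)
Reagents that add atoms: none
Why: Acid-catalysed ester hydrolysis is followed by decarboxylation of the β-keto acid 10 and then of the alkylidene β-keto acid 12 through its β,γ-unsaturated (dienol) tautomer, the same hydrolysis/decarboxylation that ends the biosynthetic sequence; the double bond settles in the conjugated endocyclic position and the product is achiral.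

**Compound list**

1 | icosanoic acid (arachidic acid) | CCCCCCCCCCCCCCCCCCCC(=O)O | starting material
2 | ethylene | C=C | starting material
3 | icosanoyl chloride | CCCCCCCCCCCCCCCCCCCC(=O)Cl | intermediate
4 | 1-chlorodocosan-3-one | CCCCCCCCCCCCCCCCCCCC(=O)CCCl | intermediate
5 | dimethyl 3-oxopentanedioate | COC(=O)CC(=O)CC(=O)OC | starting material
6 | docos-1-en-3-one | CCCCCCCCCCCCCCCCCCCC(=O)C=C | intermediate
7 | dimethyl 3-oxo-2-(3-oxodocosyl)pentanedioate (racemic) | CCCCCCCCCCCCCCCCCCCC(=O)CCC(C(=O)OC)C(=O)CC(=O)OC | intermediate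
8 | dimethyl 4-hydroxy-4-nonadecyl-2-oxocyclohexane-1,3-dicarboxylate (diastereomer mixture, racemic) | CCCCCCCCCCCCCCCCCCCC1(O)CCC(C(=O)OC)C(=O)C1C(=O)OC | intermediate
9 | dimethyl 4-nonadecyl-2-oxocyclohex-3-ene-1,3-dicarboxylate (racemic, epimerisable) | CCCCCCCCCCCCCCCCCCCC1=C(C(=O)OC)C(=O)C(C(=O)OC)CC1 | intermediate
10 | 3-(methoxycarbonyl)-4-nonadecyl-2-oxocyclohex-3-ene-1-carboxylic acid (racemic) | CCCCCCCCCCCCCCCCCCCC1=C(C(=O)OC)C(=O)C(C(=O)O)CC1 | intermediate
11 | methyl 2-nonadecyl-6-oxocyclohex-1-ene-1-carboxylate | CCCCCCCCCCCCCCCCCCCC1=C(C(=O)OC)C(=O)CCC1 | intermediate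
12 | 2-nonadecyl-6-oxocyclohex-1-ene-1-carboxylic acid | CCCCCCCCCCCCCCCCCCCC1=C(C(=O)O)C(=O)CCC1 | intermediate
13 | 3-nonadecylcyclohex-2-en-1-one | CCCCCCCCCCCCCCCCCCCC1=CC(=O)CCC1 | target

**Step count and risks**

Total step count: 3. Longest linear sequence: 3 (1 → 4 → 9 → 13).

Steps most likely to fail, most risky first:

Step 2 (highest risk). Three things can go wrong:
- A second Michael addition at the other CH2 of 5; excess 5 and slow release of 6 from 4 are meant to suppress it.
- Ring closure the other way round, with the chain ketone's α-CH2 attacking the donor ketone (Hagemann-type) or an ester (Claisen).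
- A sluggish Knoevenagel step onto an unactivated dialkyl ketone.

The fallback sets out from 4 and comes back to the route at 11. It builds the linear chain with a donor that has only one ester and cannot be alkylated twice. Compound 4 is ketalised (ethylene glycol, TsOH cat., toluene, Dean–Stark) to 2-(2-chloroethyl)-2-nonadecyl-1,3-dioxolane F2. The dilithio dianion of methyl acetoacetate (2 LDA, THF, 0 °C; Bu4NI 10 mol %) is alkylated at its terminal carbon by F2 to give methyl 6-(2-nonadecyl-1,3-dioxolan-2-yl)-3-oxohexanoate F3. Treatment with 1 M HCl/THF removes the ketal to give methyl 3,7-dioxohexacosanoate F4. Under piperidinium acetate in refluxing toluene F4 closes C2→C7 to 11, which is then carried through the conditions of step 3 with only one ester left to remove.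

Step 3. The tetrasubstituted vinylogous ester may resist hydrolysis, 12 must deconjugate before it can lose CO2, and long heating in acid could open the ring by retro-aldol and re-close it with the wrong regiochemistry.

The fallback sets out from 4 and comes back at 12. It replaces hydrolysis by water-free acidolysis of tert-butyl esters. Step 2 is repeated with commercial di-tert-butyl 3-oxopentanedioate (KOtBu in t-BuOH–THF for the first stage, to avoid transesterification; then piperidinium acetate in toluene). It passes through 6, di-tert-butyl 3-oxo-2-(3-oxodocosyl)pentanedioate F5 and the aldol di-tert-butyl 4-hydroxy-4-nonadecyl-2-oxocyclohexane-1,3-dicarboxylate F6 to di-tert-butyl 4-nonadecyl-2-oxocyclohex-3-ene-1,3-dicarboxylate F7. TFA/CH2Cl2 at rt strips both esters by E1 loss of isobutene to give 4-nonadecyl-2-oxocyclohex-3-ene-1,3-dicarboxylic acid F8. Warming F8 in toluene removes the first CO2 to give 12, which decarboxylates on to 13 as in the route.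

Step 1. Acylation of a gas with a waxy C20 acyl chloride can give oligomeric or doubly acylated material, and partial HCl loss gives the polymerisable vinyl ketone.

The fallback sets out from 3 and comes back at 6. It reverses the polarity of the two-carbon unit. Acid chloride 3 is converted under Schotten–Baumann conditions (MeNHOMe·HCl, aq. K2CO3, CH2Cl2) into N-methoxy-N-methylicosanamide F1. Vinylmagnesium bromide (1.3 equiv, THF, 0 °C) then gives 6 after inverse quench into cold 2 M HCl, which stops the liberated amine adding back to the enone. Compound 6 is used at once in step 2, where only catalytic K2CO3 is then needed in the first stage.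

**Further compounds**

F1 | step 1 | N-methoxy-N-methylicosanamide | CCCCCCCCCCCCCCCCCCCC(=O)N(C)OC
F2 | step 2 | 2-(2-chloroethyl)-2-nonadecyl-1,3-dioxolane | CCCCCCCCCCCCCCCCCCCC1(CCCl)OCCO1
F3 | step 2 | methyl 6-(2-nonadecyl-1,3-dioxolan-2-yl)-3-oxohexanoate | CCCCCCCCCCCCCCCCCCCC1(CCCC(=O)CC(=O)OC)OCCO1
F4 | step 2 | methyl 3,7-dioxohexacosanoate | CCCCCCCCCCCCCCCCCCCC(=O)CCCC(=O)CC(=O)OC
F5 | step 3 | di-tert-butyl 3-oxo-2-(3-oxodocosyl)pentanedioate | CCCCCCCCCCCCCCCCCCCC(=O)CCC(C(=O)OC(C)(C)C)C(=O)CC(=O)OC(C)(C)C
F6 | step 3 | di-tert-butyl 4-hydroxy-4-nonadecyl-2-oxocyclohexane-1,3-dicarboxylate | CCCCCCCCCCCCCCCCCCCC1(O)CCC(C(=O)OC(C)(C)C)C(=O)C1C(=O)OC(C)(C)C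
F7 | step 3 | di-tert-butyl 4-nonadecyl-2-oxocyclohex-3-ene-1,3-dicarboxylate | CCCCCCCCCCCCCCCCCCCC1=C(C(=O)OC(C)(C)C)C(=O)C(C(=O)OC(C)(C)C)CC1
F8 | step 3 | 4-nonadecyl-2-oxocyclohex-3-ene-1,3-dicarboxylic acid | CCCCCCCCCCCCCCCCCCCC1=C(C(=O)O)C(=O)C(C(=O)O)CC1
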